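Rings A and B of the target, with the axial C19 oxygen on quaternary C4 cis to the C20 methyl on C10 and the trans C5–C10 fusion, are those of (+)-podocarpic acid, whose phenolic ring C already carries C8, C9, C11 and C12 in place. Everything rests on cutting that ring: ozonolysis cleaves C12–C13 and C8=C14, deletes C13/C14 and leaves a trans-decalin with a C8 ketone and a C9–C11–C12 acid chain, C4, C5 and C10 intact. The precursor is the unprotected resin acid itself. C9 is then set by hydrogenation/equilibration, C8 by α-face epoxidation and hydride opening, and the diene by late ethylene enyne metathesis.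

Key step: step 1

Remark: (+)-podocarpic acid and (E)-4-acetoxycinnamic acid are taken as commercial; podocarpane numbering is used for 1 and labdane numbering afterwards; 3 is drawn as the open keto acid although it should equilibrate with its cyclic 8-hydroxy-12,8-olide form, and the C8 configuration of peroxide 2 is immaterial.

Step 1
Reactants: 1 (+)-podocarpic acid
Product: 3 (Z)-8-oxo-13,14,15,16,17-pentanorlabd-9(11)-ene-12,19-dioic acid, via 8-hydroperoxy-8-methoxy-13,14,15,16,17-pentanorlabd-9(11)-ene-12,19-dioic acid 2 (not isolated)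
Conditions: O3 (ca. 2 equiv, to consumption of 1), CH2Cl2/MeOH, −78 °C; then Me2S, −78 °C → rt
Reagents that add atoms: ozone, [O-][O+]=O
Why: Ozonolysis of a phenol ring: ozone adds as a 1,3-dipole to the enol-like C12=C13 bond on the unhindered side of the phenol (C11 is peri-shielded by C1–H2 and C20) and Criegee fragmentation leaves the C12 carboxylic acid; the C8=C14 bond, now the electron-richer γ,δ-bond of a dienoic acid, takes the second equivalent, and its C8 carbonyl oxide is trapped by methanol as 2 and reduced by Me2S to the ketone. The closest known reaction type is the ozonolytic degradation of phenols and aryl ethers to muconic-acid derivatives and of benzo-fused resin acids to keto acids. No ring is closed; ring C is opened and C13–C14 is deleted as glyoxal. No stereocentre is formed, and C4, C5 and C10 are untouched because none of them is enolisable in 3 (C5 is not α to the C8 carbonyl, C4 and C10 are quaternary). The selectivity needed is arrest after two equivalents: the surviving C9=C11 bond is a β-acylacrylic acid flanked by ketone and carboxyl, far less nucleophilic toward ozone at −78 °C than the phenol or the dienoic intermediate, and the C8–C9 bond is never exposed as an isolated alkene as long as the first attack is at C12–C13.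

Step 2
Reactants: 3 (Z)-8-oxo-13,14,15,16,17-pentanorlabd-9(11)-ene-12,19-dioic acid
Product: 4 8-oxo-13,14,15,16,17-pentanorlabdane-12,19-dioic acid (9α-H, CH2CO2H β-equatorial)
Conditions: H2 (1 atm), 10% Pd/C, EtOAc, rt
Reagents that add atoms: none
Why: Catalytic hydrogenation of the electron-poor C9=C11 bond should deliver hydrogen to the α-face opposite the axial C20 methyl, giving 9α-H, which is also the thermodynamic epimer α to the C8 ketone, so any 9-epimer is corrected by enolisation.

Step 3
Reactants: 4 8-oxo-13,14,15,16,17-pentanorlabdane-12,19-dioic acid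
Product: 5 dimethyl 8-oxo-13,14,15,16,17-pentanorlabdane-12,19-dioate
Conditions: MeI, K2CO3, DMF, rt
Reagents that add atoms: iodomethane, CI
Why: SN2 O-alkylation of both carboxylates (esterification) is insensitive to the hindrance of the axial C19 carboxyl and touches no stereocentre other than the equilibrating C9.

Step 4
Reactants: 5 dimethyl 8-oxo-13,14,15,16,17-pentanorlabdane-12,19-dioate
Product: 6 dimethyl 13,14,15,16-tetranorlabd-8(17)-ene-12,19-dioate
Conditions: Ph3PCH3Br, KHMDS, THF, 0 °C → 50 °C
Reagents that add atoms: methyltriphenylphosphonium bromide, C[P+](c1ccccc1)(c1ccccc1)c1ccccc1.[Br-]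
Why: Wittig methylenation of the C8 ketone with the non-stabilised ylide should leave the esters alone, with C9 held in its equatorial thermodynamic configuration and no longer epimerisable afterwards.

Step 5
Reactants: 6 dimethyl 13,14,15,16-tetranorlabd-8(17)-ene-12,19-dioate
Product: 7 13,14,15,16-tetranorlabd-8(17)-ene-12,19-diol
Conditions: LiAlH4, THF, 0 °C → reflux; aqueous NaOH work-up
Reagents that add atoms: none
Why: LiAlH4 reduction should convert both methyl esters into primary alcohols, the isolated 8(17)-alkene being inert and no stereocentre affected.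

Step 6
Reactants: 7 13,14,15,16-tetranorlabd-8(17)-ene-12,19-diol
Product: 8 19-hydroxy-13,14,15,16-tetranorlabd-8(17)-en-12-yl 4-methylbenzenesulfonate
Conditions: TsCl (1.1 equiv), Et3N, DMAP (cat.), CH2Cl2, 0 °C
Reagents that add atoms: 4-toluenesulfonyl chloride, Cc1ccc(cc1)S(=O)(=O)Cl
Why: Selective sulfonylation should occur at the unhindered C12 primary alcohol, since the C19 alcohol is neopentyl, axial and 1,3-diaxial to C20.

Step 7
Reactants: 8 19-hydroxy-13,14,15,16-tetranorlabd-8(17)-en-12-yl 4-methylbenzenesulfonate
Product: 9 15,16-dinorlabd-8(17)-en-13-yn-19-ol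
Conditions: lithium acetylide–ethylenediamine complex (4 equiv), DMSO, rt
Reagents that add atoms: lithium acetylide–ethylenediamine complex, [Li+].[C-]#C.NCCN
Why: SN2 alkylation of acetylide by the primary tosylate should outrun E2 because C11 is unbranched, the excess reagent merely deprotonating the C19 alcohol.

Step 8
Reactants: 9 15,16-dinorlabd-8(17)-en-13-yn-19-ol
Product: 10 8α,17-epoxy-15,16-dinorlabd-13-yn-19-ol
Conditions: mCPBA, NaHCO3, CH2Cl2, 0 °C
Reagents that add atoms: meta-chloroperoxybenzoic acid, OOC(=O)c1cccc(Cl)c1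
Why: Prilezhaev epoxidation should occur from the equatorial α-face of the exocyclic alkene because the β-face is shielded by the 1,3-diaxial C20 methyl, which sets the C8–O bond α, while the terminal alkyne is far less reactive toward the peracid.

Step 9
Reactants: 10 8α,17-epoxy-15,16-dinorlabd-13-yn-19-ol
Product: 11 15,16-dinorlabd-13-yne-8α,19-diol
Conditions: LiAlH4, THF, 0 °C → 40 °C; aqueous NaOH work-up
Reagents that add atoms: none
Why: SN2 hydride opening of the 2,2-disubstituted epoxide at primary C17 should turn C17 into the β-methyl and leave the α C8–O bond as the tertiary alcohol with C8 untouched, the alkyne being only deprotonated.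

Step 10
Reactants: 11 15,16-dinorlabd-13-yne-8α,19-diol
Product: 12 labda-13(16),14-diene-8α,19-diol
Conditions: ethylene (1 atm), Grubbs second-generation catalyst (5 mol %), toluene, 80 °C
Reagents that add atoms: ethylene, C=C
Why: Ethylene–alkyne cross enyne metathesis should add the Ru-methylidene across the terminal alkyne and turn the vinylcarbene over with ethylene to give the 2-substituted 1,3-butadiene directly, free alcohols being tolerated and ethylene suppressing secondary metathesis of the diene.

Step 11
Reactants: 12 labda-13(16),14-diene-8α,19-diol; 13 (E)-4-acetoxycinnamic acid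
Product: 15 8α-hydroxylabda-13(16),14-dien-19-yl (E)-4-acetoxycinnamate, via (E)-4-acetoxycinnamoyl chloride 14 (not isolated)
Conditions: 13, (COCl)2, DMF (cat.), CH2Cl2, 0 °C → rt, evaporate; then 12, Et3N, DMAP (cat.), CH2Cl2, 0 °C → rt
Reagents that add atoms: none
Why: DMAP-catalysed acylation by the acid chloride should take place at the primary C19 alcohol only, the tertiary 8α-alcohol being too hindered, with the E geometry of the cinnamoyl unit carried through.

Step 12
Reactants: 15 8α-hydroxylabda-13(16),14-dien-19-yl (E)-4-acetoxycinnamate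
Product: 16 8α-hydroxylabda-13(16),14-dien-19-yl (E)-4-hydroxycinnamate (target)
Conditions: K2CO3 (0.3 equiv), MeOH, 0 °C
Reagents that add atoms: none
Why: Base-catalysed methanolysis (transesterification) should remove the aryl acetate, which is far more electrophilic than the conjugated neopentyl cinnamate, and the phenoxide formed deactivates the cinnamate further.

Compound list
1 | (+)-podocarpic acid, 12-hydroxypodocarpa-8,11,13-trien-19-oic acid (4β-CO2H, 4α-CH3, 5α-H, 10β-CH3) | Oc1ccc2c(c1)[C@@]1(C)CCC[C@](C)(C(=O)O)[C@@H]1CC2 | starting material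
2 | (Z)-8-hydroperoxy-8-methoxy-13,14,15,16,17-pentanorlabd-9(11)-ene-12,19-dioic acid (methanol-trapped carbonyl oxide, C8 configuration immaterial) | OC(=O)/C=C1/[C@@]2(C)CCC[C@](C)(C(=O)O)[C@@H]2CCC1(OC)OO | intermediate
3 | (Z)-8-oxo-13,14,15,16,17-pentanorlabd-9(11)-ene-12,19-dioic acid (open form of the pseudo-acid) | OC(=O)/C=C1/[C@@]2(C)CCC[C@](C)(C(=O)O)[C@@H]2CCC1=O | intermediate
4 | 8-oxo-13,14,15,16,17-pentanorlabdane-12,19-dioic acid (5α-H, 9α-H, 10β-CH3) | OC(=O)C[C@@H]1[C@@]2(C)CCC[C@](C)(C(=O)O)[C@@H]2CCC1=O | intermediate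
5 | dimethyl 8-oxo-13,14,15,16,17-pentanorlabdane-12,19-dioate | COC(=O)C[C@@H]1[C@@]2(C)CCC[C@](C)(C(=O)OC)[C@@H]2CCC1=O | intermediate
6 | dimethyl 13,14,15,16-tetranorlabd-8(17)-ene-12,19-dioate | COC(=O)C[C@@H]1[C@@]2(C)CCC[C@](C)(C(=O)OC)[C@@H]2CCC1=C | intermediate
7 | 13,14,15,16-tetranorlabd-8(17)-ene-12,19-diol | OCC[C@@H]1[C@@]2(C)CCC[C@](C)(CO)[C@@H]2CCC1=C | intermediate
8 | 19-hydroxy-13,14,15,16-tetranorlabd-8(17)-en-12-yl 4-methylbenzenesulfonate | Cc1ccc(cc1)S(=O)(=O)OCC[C@@H]1[C@@]2(C)CCC[C@](C)(CO)[C@@H]2CCC1=C | intermediate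
9 | 15,16-dinorlabd-8(17)-en-13-yn-19-ol | C#CCC[C@@H]1[C@@]2(C)CCC[C@](C)(CO)[C@@H]2CCC1=C | intermediate
10 | 8α,17-epoxy-15,16-dinorlabd-13-yn-19-ol | C#CCC[C@@H]1[C@@]2(C)CCC[C@](C)(CO)[C@@H]2CC[C@]13CO3 | intermediate
11 | 15,16-dinorlabd-13-yne-8α,19-diol (8α-OH, 8β-CH3) | C#CCC[C@@H]1[C@@]2(C)CCC[C@](C)(CO)[C@@H]2CC[C@@]1(C)O | intermediate
12 | labda-13(16),14-diene-8α,19-diol | C=CC(=C)CC[C@@H]1[C@@]2(C)CCC[C@](C)(CO)[C@@H]2CC[C@@]1(C)O | intermediate
13 | (E)-4-acetoxycinnamic acid | CC(=O)Oc1ccc(/C=C/C(=O)O)cc1 | starting material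
14 | (E)-4-acetoxycinnamoyl chloride | CC(=O)Oc1ccc(/C=C/C(Cl)=O)cc1 | intermediate
15 | 8α-hydroxylabda-13(16),14-dien-19-yl (E)-4-acetoxycinnamate | C=CC(=C)CC[C@@H]1[C@@]2(C)CCC[C@](C)(COC(=O)/C=C/c3ccc(OC(C)=O)cc3)[C@@H]2CC[C@@]1(C)O | intermediate
16 | 8α-hydroxylabda-13(16),14-dien-19-yl (E)-4-hydroxycinnamate | C=CC(=C)CC[C@@H]1[C@@]2(C)CCC[C@](C)(COC(=O)/C=C/c3ccc(O)cc3)[C@@H]2CC[C@@]1(C)O | target

Total step count: 12
Longest linear sequence: 12 steps (1 → 16)

Steps most likely to fail

Step 1. The ozone may not stop cleanly: over-oxidation of the C9=C11 bond, or a first attack at C11–C12 that exposes the C8=C9 bond and opens ring B, would erode the decalin.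

Step 10. The ruthenium carbene may be arrested by the free diol or consumed in alkyne oligomerisation, and the product diene may undergo secondary metathesis. The fallback sets out from 11 and comes back at 12, building the diene by cross-coupling. Markovnikov hydrosilylation of the terminal alkyne with benzyldimethylsilane and [Cp*Ru(MeCN)3]PF6 (CH2Cl2, rt) should give the 1,1-disubstituted vinylsilane 13-(benzyldimethylsilyl)-14,15-dinorlabd-13(16)-ene-8α,19-diol F1. Fluoride-promoted palladium coupling (Pd2(dba)3, TBAF, THF) with vinyl bromide should then give 12.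

Step 4. The basic ylide may enolise the hindered C8 ketone instead of adding, with Claisen-type closure of the C7 enolate onto the C12 ester and incomplete methylenation. The fallback sets out from 5 and comes back at 6 by addition–elimination. The weakly basic cerium reagent from Me3SiCH2MgCl/CeCl3 (THF, −78 °C) should add to the ketone only, from the α-face, and give dimethyl 8β-hydroxy-17-(trimethylsilyl)-13,14,15,16-tetranorlabdane-12,19-dioate F2. Acid-promoted Peterson elimination (BF3·OEt2, CH2Cl2, 0 °C) should then give 6.

Further compounds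
F1 | step 10 | 13-(benzyldimethylsilyl)-14,15-dinorlabd-13(16)-ene-8α,19-diol | C=C([Si](C)(C)Cc1ccccc1)CC[C@@H]1[C@@]2(C)CCC[C@](C)(CO)[C@@H]2CC[C@@]1(C)O
F2 | step 4 | dimethyl 8β-hydroxy-17-(trimethylsilyl)-13,14,15,16-tetranorlabdane-12,19-dioate | COC(=O)C[C@@H]1[C@@]2(C)CCC[C@](C)(C(=O)OC)[C@@H]2CC[C@]1(C[Si](C)(C)C)O
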